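**Retrosynthetic overview**

- Target 7 ⇐ quinone monoketal 8 by reductive loss of one C8 methoxide (Zn/AcOH); 8 ⇐ 5-hydroxy-7-methoxyflavone 5 + methanol by four-electron anodic methoxylation, which forms both C8–O bonds.
- 5 ⇐ β-diketone 4 by acid cyclodehydration (the pyranone C ring, the only ring made); 4 ⇐ acetophenone 3 + acid chloride 2 (from acid 1) by C-aroylation of the lithium polyanion.
- Feature the strategy rests on: in the benzo (A) ring of the chromone, the free C5–OH and the C8–OMe are para to each other, i.e. a hydroquinone monomethyl ether. C8 lies between C7–OMe and the ring oxygen O1 on C8a. The C8 oxygen can therefore be written onto the C8–H of a symmetric, phloroglucinol-derived 5,7-dioxygenated flavone by oxidation of the C5 phenol, and the chelated C5–OH is left as the only free hydroxyl.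
- Ring order: A and B rings are bought; C ring closed in step 3; A ring dearomatised in step 4 and rearomatised in step 5.

Key step: step 4

Remark: the target has no stereocentre, so the single-enantiomer requirement is met trivially. Compound 7 (the target) is also passed through transiently in step 4, where it cannot be held because it is oxidised more easily than 5; it is isolated only in step 5.

**Route**

Step 1
Reactants: 1 2,3-dimethoxybenzoic acid
Product: 2 2,3-dimethoxybenzoyl chloride
Conditions: (COCl)2 (1.3 equiv), DMF (cat.), CH2Cl2, 0 °C → rt; evaporate, use crude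
Reagents that add atoms: oxalyl chloride, O=C(Cl)C(=O)Cl
Why: Vilsmeier-catalysed acid chloride formation is routine for electron-rich benzoic acids, and the two aryl methyl ethers are inert to it.

Step 2
Reactants: 3 2',6'-dihydroxy-4'-methoxyacetophenone; 2 2,3-dimethoxybenzoyl chloride
Product: 4 1-(2,6-dihydroxy-4-methoxyphenyl)-3-(2,3-dimethoxyphenyl)propane-1,3-dione (diketone, in equilibrium with its enol and cyclic hemiketal forms)
Conditions: LiHMDS (4.2 equiv), THF, −78 → −10 °C; recool to −78 °C, 2 (1.0 equiv), → rt; aq. HCl work-up
Reagents that add atoms: none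
Why: Claisen-type C-acylation of the lithium polyanion (bis-phenoxide enolate) of an unprotected hydroxyacetophenone with one equivalent of aroyl chloride should give the β-diketone directly, since the enolate carbon is the most nucleophilic site, any O-aroylated material is funnelled to the same diketone by Baker–Venkataraman acyl transfer under the excess base, and the fourth equivalent of base covers the acidic product.

Step 3
Reactants: 4 1-(2,6-dihydroxy-4-methoxyphenyl)-3-(2,3-dimethoxyphenyl)propane-1,3-dione
Product: 5 2-(2,3-dimethoxyphenyl)-5-hydroxy-7-methoxychromen-4-one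
Conditions: H2SO4 (0.5% v/v) in AcOH, 95 °C
Reagents that add atoms: none
Why: Acid-catalysed cyclodehydration of an o-hydroxyaryl β-diketone (6-exo hemiketal formation, then loss of water) closes the pyranone, and because the two ortho hydroxyls of 4 are equivalent either one gives the same flavone, the other becoming the chelated C5–OH.

Step 4
Reactants: 5 2-(2,3-dimethoxyphenyl)-5-hydroxy-7-methoxychromen-4-one; 6 methanol
Product: 8 2-(2,3-dimethoxyphenyl)-7,8,8-trimethoxy-8H-chromene-4,5-dione, via 2-(2,3-dimethoxyphenyl)-5-hydroxy-7,8-dimethoxychromen-4-one 7 (not isolated)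
Conditions: divided cell (glass frit), reticulated vitreous carbon anode, Pt cathode, 0.1 M LiClO4, 2,6-lutidine (4 equiv, anolyte), MeOH–CH2Cl2 (4:1), anode held at the first phenol wave (about +1.0 V vs Ag/AgCl, set by cyclic voltammetry), 0 °C, 4 F/mol; NaHCO3 work-up, Et3N-deactivated silica
Reagents that add atoms: methanol (6), CO
Why: Proposed new method: anodic oxidation in methanol to p-quinone monoketals is established for simple para-unsubstituted phenols and p-methoxyphenols (chemical counterpart: PhI(OAc)2/MeOH) but has not been shown on a C4-carbonyl-chelated 5-hydroxychromone, so the step extrapolates that reaction type to a new substrate class. Proton-coupled two-electron oxidation of the C5 phenol should give a phenoxonium ion with charge at C6, C8 and C4a; methanol adds at C8 and loss of H8 gives the hydroquinone monomethyl ether 7, which is oxidised at a lower potential than 5 and so should go on at once, through the C8 oxocarbenium ion and a second methanol capture, to the 8,8-dimethoxy dienone 8. Two C8–O bonds are formed, no ring is closed, and no stereocentre arises because C8 carries two identical methoxy groups. The step needs capture at C8 (para) rather than C6 (ortho) and oxidation of the A ring rather than the B ring. Para capture is the normal course for phenoxonium ions and C8 is the position at which oxidants are known to attack 5-hydroxyflavones, while the phloroglucinol-type A-ring phenol should be oxidised well below the dimethoxyphenyl B ring, which is conjugated to the electron-poor pyranone, so holding the anode at the first wave should secure chemoselectivity. The divided cell and the lutidine buffer keep cathodic methoxide away from the electrophilic C2 of the pyranone and keep anodic acid away from the ketal.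

Step 5
Reactants: 8 2-(2,3-dimethoxyphenyl)-7,8,8-trimethoxy-8H-chromene-4,5-dione
Product: 7 5-hydroxy-2',3',7,8-tetramethoxyflavone [2-(2,3-dimethoxyphenyl)-5-hydroxy-7,8-dimethoxychromen-4-one], the target
Conditions: Zn dust (5 equiv), AcOH (10 equiv), dry THF, 0 °C → rt
Reagents that add atoms: none
Why: Reductive aromatisation of a quinone monoketal (two-electron reduction of the dienone, then expulsion of one C8 methoxide) is a known route to p-methoxyphenols and should leave the C5–OH as the only free hydroxyl, while anhydrous conditions avoid ketal hydrolysis and the flavone enone is not reduced by zinc at this temperature.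

**Compound list**

1 | 2,3-dimethoxybenzoic acid | COc1cccc(C(=O)O)c1OC | starting material
2 | 2,3-dimethoxybenzoyl chloride | COc1cccc(C(=O)Cl)c1OC | intermediate
3 | 2',6'-dihydroxy-4'-methoxyacetophenone | CC(=O)c1c(O)cc(OC)cc1O | starting material
4 | 1-(2,6-dihydroxy-4-methoxyphenyl)-3-(2,3-dimethoxyphenyl)propane-1,3-dione | COc1cccc(C(=O)CC(=O)c2c(O)cc(OC)cc2O)c1OC | intermediate
5 | 2-(2,3-dimethoxyphenyl)-5-hydroxy-7-methoxychromen-4-one | COc1cccc(-c2cc(=O)c3c(O)cc(OC)cc3o2)c1OC | intermediate
6 | methanol | CO | starting material
7 | 5-hydroxy-2',3',7,8-tetramethoxyflavone | COc1cccc(-c2cc(=O)c3c(O)cc(OC)c(OC)c3o2)c1OC | target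
8 | 2-(2,3-dimethoxyphenyl)-7,8,8-trimethoxy-8H-chromene-4,5-dione | COc1cccc(C2=CC(=O)C3=C(O2)C(OC)(OC)C(OC)=CC3=O)c1OC | intermediate

**Step count**

Total steps: 5. Longest linear sequence: 5 (steps 1 to 5 from acid 1).

**Steps most likely to fail, with fallbacks**

1. Step 4 (proposed new method). The chelated phenol may be oxidised too sluggishly to compete with solvent or B-ring oxidation, methanol capture may go partly to C6, or the dienone may be lost by methanol addition at C2 or by ketal hydrolysis during isolation. The fallback is known chemistry and sets out from 5. Elbs persulfate oxidation (K2S2O8, aq. KOH, pyridine, 10–20 °C) should put a sulfate para to the C5–OH and give potassium 2-(2,3-dimethoxyphenyl)-5-hydroxy-7-methoxy-4-oxochromen-8-yl sulfate F1. Acid hydrolysis (aq. HCl, Na2SO3, 90 °C) should then give 2-(2,3-dimethoxyphenyl)-5,8-dihydroxy-7-methoxychromen-4-one F2. Methylation with Me2SO4 (1.05 equiv), K2CO3, acetone, reflux should alkylate only the unchelated C8–OH, since the C5–OH is held by the C4 carbonyl. The fallback comes back to the route at 7 and bypasses step 5.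

2. Step 5. Adventitious water and acid could hydrolyse the ketal to the 5,8-quinone faster than it is reduced, or reduction could run on into the pyranone C2=C3 bond. The fallback sets out from 8 and makes hydrolysis the intended path. Dilute HCl in aqueous THF should give 2-(2,3-dimethoxyphenyl)-7-methoxychromene-4,5,8-trione F3. Na2S2O4 (EtOAc/water) should reduce it to 2-(2,3-dimethoxyphenyl)-5,8-dihydroxy-7-methoxychromen-4-one F2, and the selective C8–O-methylation described above then returns to the route at 7.

3. Step 2. The polyanion may precipitate or enolise incompletely, so that O-aroylation and multiple acylation compete with C-acylation. The fallback is the classical ester route and sets out from 3 and 2. Aroylation with 2 (2.3 equiv), pyridine, DMAP (cat.) should give 2-acetyl-5-methoxy-1,3-phenylene bis(2,3-dimethoxybenzoate) F4. Baker–Venkataraman rearrangement (powdered KOH, pyridine, 50 °C) should give 2-[3-(2,3-dimethoxyphenyl)-3-oxopropanoyl]-3-hydroxy-5-methoxyphenyl 2,3-dimethoxybenzoate F5. Cyclodehydration (H2SO4/AcOH, 95 °C) should give 2-(2,3-dimethoxyphenyl)-7-methoxy-4-oxochromen-5-yl 2,3-dimethoxybenzoate F6. Saponification (K2CO3, MeOH–H2O, then acidification) comes back to the route at 5 and returns acid 1.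

**Further compounds**

F1 | step 4 | potassium 2-(2,3-dimethoxyphenyl)-5-hydroxy-7-methoxy-4-oxochromen-8-yl sulfate | COc1cccc(-c2cc(=O)c3c(O)cc(OC)c(OS(=O)(=O)[O-])c3o2)c1OC.[K+]
F2 | step 4 | 2-(2,3-dimethoxyphenyl)-5,8-dihydroxy-7-methoxychromen-4-one | COc1cccc(-c2cc(=O)c3c(O)cc(OC)c(O)c3o2)c1OC
F3 | step 5 | 2-(2,3-dimethoxyphenyl)-7-methoxychromene-4,5,8-trione | COc1cccc(C2=CC(=O)C3=C(O2)C(=O)C(OC)=CC3=O)c1OC
F4 | step 2 | 2-acetyl-5-methoxy-1,3-phenylene bis(2,3-dimethoxybenzoate) | CC(=O)c1c(OC(=O)c2cccc(OC)c2OC)cc(OC)cc1OC(=O)c1cccc(OC)c1OC
F5 | step 2 | 2-[3-(2,3-dimethoxyphenyl)-3-oxopropanoyl]-3-hydroxy-5-methoxyphenyl 2,3-dimethoxybenzoate | COc1cccc(C(=O)CC(=O)c2c(O)cc(OC)cc2OC(=O)c2cccc(OC)c2OC)c1OC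
F6 | step 2 | 2-(2,3-dimethoxyphenyl)-7-methoxy-4-oxochromen-5-yl 2,3-dimethoxybenzoate | COc1cccc(-c2cc(=O)c3c(OC(=O)c4cccc(OC)c4OC)cc(OC)cc3o2)c1OC
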